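Everything rests on cutting ring B at C1–C2 and C3–C4 (tetralin numbering; ring A aromatic, ring B saturated). The feature exploited is that the two benzylic carbons of ring B, C1 (aryl-bearing) and C4 (CH2), flank a trans C2–C3 pair whose CH2OMe arms are reduced fumarate carboxyls. Heating a racemic 1-aryl-5,6-dimethoxy-1,3-dihydrobenzo[c]thiophene 2,2-dioxide expels SO2, erases its stereocentre and unmasks the (E)-α-aryl o-quinodimethane of ring A. The fumarate diester of methyl lactate traps it. This single operation closes ring B, forms two C–C bonds and sets C1, C2 and C3. LiAlH4 reduction, which also strips the auxiliary, and double O-methylation then give phyltetralin.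

Key step: step 6

Configuration check: the target SMILES reads as (1R,2S,3S), with the aryl group trans to the C2 arm and the C2 arm trans to the C3 arm (all-trans).

In the uncatalysed cycloaddition the open face of the lactate fumarate has to be the Si,Si face; the sense is to be verified at the diol stage, and the lactate enantiomer used in step 5 is chosen by trial.

Step 1
Reactants: 1 2-bromo-4,5-dimethoxybenzyl alcohol; 2 veratraldehyde (3,4-dimethoxybenzaldehyde)
Product: 4 rac-(3,4-dimethoxyphenyl)[2-(hydroxymethyl)-4,5-dimethoxyphenyl]methanol, via dilithio species 3 (not isolated)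
Conditions: n-BuLi (2.2 equiv), THF, −78 °C; then 2, −78 → 0 °C; H2O
Reagents that add atoms: n-butyllithium, [Li]CCCC (source of the lithium in 3; none of its atoms stays in 4)
Why: O-deprotonation and fast bromine–lithium exchange give the alkoxide-bearing aryllithium 3, whose 1,2-addition to the non-enolisable aldehyde 2 forms the diaryl carbinol as a racemate, which is harmless because this stereocentre is erased in step 6.

Step 2
Reactants: 4 rac-(3,4-dimethoxyphenyl)[2-(hydroxymethyl)-4,5-dimethoxyphenyl]methanol
Product: 5 rac-1-[bromo(3,4-dimethoxyphenyl)methyl]-2-(bromomethyl)-4,5-dimethoxybenzene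
Conditions: PBr3 (0.8 equiv), CH2Cl2, −10 → 0 °C; decanted from the acid residue, concentrated cold, used at once
Reagents that add atoms: phosphorus tribromide, BrP(Br)Br
Why: Deoxybromination through phosphite esters works readily on both para-methoxy-activated benzylic alcohols, and any internal ether formed by capture of the diarylmethyl cation should be reopened by the HBr present because that C–O bond ionises easily.

Step 3
Reactants: 5 rac-1-[bromo(3,4-dimethoxyphenyl)methyl]-2-(bromomethyl)-4,5-dimethoxybenzene
Product: 6 rac-1-(3,4-dimethoxyphenyl)-5,6-dimethoxy-1,3-dihydrobenzo[c]thiophene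
Conditions: Na2S (anhydrous, 1.2 equiv), DMF, 0 °C → rt, slow addition of 5
Reagents that add atoms: sodium sulfide, [Na+].[Na+].[S-2]
Why: Twofold nucleophilic substitution by sulfide, first at the primary benzylic carbon and then as a 5-exo-tet closure at the very reactive diarylmethyl carbon, builds the five-membered thioether ring, while dilution and an aprotic medium hold back bridging and solvolysis.

Step 4
Reactants: 6 rac-1-(3,4-dimethoxyphenyl)-5,6-dimethoxy-1,3-dihydrobenzo[c]thiophene
Product: 7 rac-1-(3,4-dimethoxyphenyl)-5,6-dimethoxy-1,3-dihydrobenzo[c]thiophene 2,2-dioxide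
Conditions: mCPBA (2.2 equiv), CH2Cl2, 0 °C → rt
Reagents that add atoms: 3-chloroperbenzoic acid, O=C(OO)c1cccc(Cl)c1
Why: Peracid S-oxidation to the sulfone level is far faster than any attack on the dimethoxyarenes, so the oxidation should be chemoselective at low temperature.

Step 5
Reactants: 8 fumaryl chloride; 9 methyl lactate (2.1 equiv), of the handedness that delivers (1R,2S,3S)-12
Product: 10 bis(1-methoxy-1-oxopropan-2-yl) fumarate
Conditions: toluene, 90 °C, N2 sweep, no base
Reagents that add atoms: none
Why: Twofold alcoholysis of the acid chloride (esterification) breaks neither the C–O bond at the lactate stereocentre nor the (E)-alkene, and leaving out amine base avoids enolisation of the lactate and decomposition of the acid chloride.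

Step 6
Reactants: 7 rac-1-(3,4-dimethoxyphenyl)-5,6-dimethoxy-1,3-dihydrobenzo[c]thiophene 2,2-dioxide; 10 bis(1-methoxy-1-oxopropan-2-yl) fumarate (2 equiv)
Product: 12 bis(1-methoxy-1-oxopropan-2-yl) (1R,2S,3S)-1-(3,4-dimethoxyphenyl)-6,7-dimethoxy-1,2,3,4-tetrahydronaphthalene-2,3-dicarboxylate, via (E)-o-quinodimethane 11 (not isolated)
Conditions: BHT (cat.), 1,2-dichlorobenzene, 160–180 °C, argon sweep; chromatography, then crystallisation
Reagents that add atoms: none
Why: Heating 7 causes a concerted, disrotatory cheletropic loss of SO2 in which the aryl group turns outward to avoid the opposite methylene, so both enantiomers of the sulfone collapse to the one achiral (E)-diene 11. 11 then adds to 10 in a concerted, suprafacial–suprafacial, normal-electron-demand Diels–Alder reaction driven by the return of aromaticity to ring A; the closest known reaction type is the trapping of sulfone-derived α-aryl o-quinodimethanes by fumarates of chiral α-hydroxy esters. Ring B, a six-membered carbocycle, is closed by intermolecular (4+2) annulation, with C1–C2 and C3–C4 made in the same event. C2 and C3 are trans because the (E)-alkene geometry is carried over, and their absolute sense is set by the two lactate units: in the twofold-symmetric s-cis,s-cis conformer with Z-ester geometry both CO2Me groups of the chosen enantiomer stand over the Re,Re face, so the diene should bond to the Si,Si face and give 2S,3S. C1 is set relative to C2 by the (E)-geometry of 11 together with the orientation that puts the C3 ester endo under ring A and the C2 ester exo, which leads to the 1,2-trans (1R) product. The step thus needs facial and endo/exo selectivity: the first rests on the two cooperating auxiliaries, the second only on steric repulsion between the twisted C1 aryl group and a bulky C2 ester lying beneath it, so 12 is separated from its diastereomers by chromatography and crystallisation, without any base treatment, before it is carried on.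

Step 7
Reactants: 12 bis(1-methoxy-1-oxopropan-2-yl) (1R,2S,3S)-1-(3,4-dimethoxyphenyl)-6,7-dimethoxy-1,2,3,4-tetrahydronaphthalene-2,3-dicarboxylate
Product: 13 [(1R,2S,3S)-1-(3,4-dimethoxyphenyl)-6,7-dimethoxy-1,2,3,4-tetrahydronaphthalene-2,3-diyl]dimethanol
Conditions: LiAlH4 (4 equiv), THF, 0 °C → rt; H2O, aq NaOH work-up
Reagents that add atoms: none
Why: LiAlH4 ester reduction of all four ester groups turns the C2 and C3 carboxyls into CH2OH faster than they can enolise (and the all-trans array is the stable one anyway), while the auxiliary leaves as water-soluble propane-1,2-diol and methanol.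

Step 8
Reactants: 13 [(1R,2S,3S)-1-(3,4-dimethoxyphenyl)-6,7-dimethoxy-1,2,3,4-tetrahydronaphthalene-2,3-diyl]dimethanol
Product: 14 phyltetralin, (1R,2S,3S)-1-(3,4-dimethoxyphenyl)-6,7-dimethoxy-2,3-bis(methoxymethyl)-1,2,3,4-tetrahydronaphthalene
Conditions: NaH (3 equiv), MeI (4 equiv), THF, 0 °C → rt
Reagents that add atoms: iodomethane, CI
Why: Williamson ether synthesis on two unhindered primary alkoxides should be clean, and since no stereocentre carries an acidic hydrogen any more the configuration is retained.

Compound list
1 | 2-bromo-4,5-dimethoxybenzyl alcohol | COc1cc(Br)c(CO)cc1OC | starting material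
2 | veratraldehyde (3,4-dimethoxybenzaldehyde) | COc1ccc(C=O)cc1OC | starting material
3 | lithium (2-lithio-4,5-dimethoxyphenyl)methanolate (dilithio species) | [Li]OCc1cc(OC)c(OC)cc1[Li] | intermediate
4 | rac-(3,4-dimethoxyphenyl)[2-(hydroxymethyl)-4,5-dimethoxyphenyl]methanol | COc1ccc(C(O)c2cc(OC)c(OC)cc2CO)cc1OC | intermediate
5 | rac-1-[bromo(3,4-dimethoxyphenyl)methyl]-2-(bromomethyl)-4,5-dimethoxybenzene | COc1ccc(C(Br)c2cc(OC)c(OC)cc2CBr)cc1OC | intermediate
6 | rac-1-(3,4-dimethoxyphenyl)-5,6-dimethoxy-1,3-dihydrobenzo[c]thiophene | COc1ccc(C2SCc3cc(OC)c(OC)cc32)cc1OC | intermediate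
7 | rac-1-(3,4-dimethoxyphenyl)-5,6-dimethoxy-1,3-dihydrobenzo[c]thiophene 2,2-dioxide | COc1ccc(C2c3cc(OC)c(OC)cc3CS2(=O)=O)cc1OC | intermediate
8 | fumaryl chloride | O=C(Cl)/C=C/C(Cl)=O | starting material
9 | methyl lactate (single enantiomer; the SMILES of 9, 10 and 12 omit its configuration) | CC(O)C(=O)OC | starting material
10 | bis(1-methoxy-1-oxopropan-2-yl) fumarate | CC(C(=O)OC)OC(=O)/C=C/C(=O)OC(C)C(=O)OC | intermediate
11 | (5E)-5-(3,4-dimethoxybenzylidene)-2,3-dimethoxy-6-methylidenecyclohexa-1,3-diene (aryl outward) | COc1ccc(/C=C2\C=C(OC)C(OC)=CC2=C)cc1OC | intermediate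
12 | bis(1-methoxy-1-oxopropan-2-yl) (1R,2S,3S)-1-(3,4-dimethoxyphenyl)-6,7-dimethoxy-1,2,3,4-tetrahydronaphthalene-2,3-dicarboxylate (all-trans) | CC(C(=O)OC)OC(=O)[C@H]1Cc2cc(OC)c(OC)cc2[C@@H](c2ccc(OC)c(OC)c2)[C@@H]1C(=O)OC(C)C(=O)OC | intermediate
13 | [(1R,2S,3S)-1-(3,4-dimethoxyphenyl)-6,7-dimethoxy-1,2,3,4-tetrahydronaphthalene-2,3-diyl]dimethanol | OC[C@H]1Cc2cc(OC)c(OC)cc2[C@@H](c2ccc(OC)c(OC)c2)[C@@H]1CO | intermediate
14 | phyltetralin, (1R,2S,3S) | COC[C@H]1Cc2cc(OC)c(OC)cc2[C@@H](c2ccc(OC)c(OC)c2)[C@@H]1COC | target

Total step count: 8. Longest linear sequence: 7 (steps 1, 2, 3, 4, 6, 7, 8).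

Steps most likely to fail

**Step 6 (key step).**
- The orientation with the C2 ester endo may compete or even prevail.
- Facial discrimination may erode at the temperature that SO2 loss requires.
- The diene may be lost through electrocyclisation or dimerisation.
- Alkoxide equilibration of the crude auxiliary-bearing adducts is no cure. Adducts formed on the same fumarate face but differing at C1 would, on inversion of C2 and C3, drift into the mirror-image all-trans series and lower the enantiopurity.

Fallback: stereocontrol by resolution instead of by auxiliary. Setting out from 7, thermolysis under the same conditions with dimethyl fumarate (COC(=O)/C=C/C(=O)OC) gives racemic adducts via 11. NaOMe in MeOH is legitimate in the racemic series and should converge all C2/C3 epimers on the racemic all-trans dimethyl ester F1, the isomer that can hold all three substituents (pseudo)equatorial. LiAlH4 in THF then gives the racemic diol F2. Preparative chromatography on a cellulose tris(3,5-dimethylphenylcarbamate) phase delivers the (1R,2S,3S)-enantiomer, which is 13, where the route is rejoined.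

**Step 2.** Easy ionisation at the diarylmethyl carbon may divert material through internal etherification, hydrolysis on handling or Friedel–Crafts self-condensation.

Fallback: bring in sulfur before the carbinol, so that no dihalide is needed. Setting out from 1, 2-methylpropane-2-thiol and ZnI2 in 1,2-dichloroethane give the tert-butyl thioether F3. n-BuLi in THF at −78 °C gives the aryllithium F4, which adds to 2 to give the carbinol F5. CF3CO2H with anisole in CH2Cl2 ionises the carbinol, the thioether sulfur captures the cation, and the sulfonium ion sheds 2-methylpropene. This gives 6, where the route is rejoined.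

**Step 3.** Intermolecular sulfide bridging and solvolysis of the labile bromide may outrun ring closure.

Fallback: introduce sulfur already at the sulfinate level. Setting out from 5, HOCH2SO2Na and Bu4NBr in DMF at 0 °C give the sultine F6 by S-alkylation at the primary carbon, loss of formaldehyde and O-closure at the diarylmethyl carbon. Warming it in toluene in a closed vessel lets it fragment to 11 and SO2, which recombine cheletropically to the more stable sulfone 7. The route is rejoined there, with 6 and step 4 bypassed.

Further compounds
F1 | step 6 | rac-dimethyl (1R*,2S*,3S*)-1-(3,4-dimethoxyphenyl)-6,7-dimethoxy-1,2,3,4-tetrahydronaphthalene-2,3-dicarboxylate (both enantiomers) | COC(=O)[C@H]1Cc2cc(OC)c(OC)cc2[C@@H](c2ccc(OC)c(OC)c2)[C@@H]1C(=O)OC.COC(=O)[C@@H]1Cc2cc(OC)c(OC)cc2[C@H](c2ccc(OC)c(OC)c2)[C@H]1C(=O)OC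
F2 | step 6 | rac-[(1R*,2S*,3S*)-1-(3,4-dimethoxyphenyl)-6,7-dimethoxy-1,2,3,4-tetrahydronaphthalene-2,3-diyl]dimethanol (both enantiomers) | OC[C@H]1Cc2cc(OC)c(OC)cc2[C@@H](c2ccc(OC)c(OC)c2)[C@@H]1CO.OC[C@@H]1Cc2cc(OC)c(OC)cc2[C@H](c2ccc(OC)c(OC)c2)[C@H]1CO
F3 | step 2 | 1-bromo-2-[(tert-butylsulfanyl)methyl]-4,5-dimethoxybenzene | COc1cc(Br)c(CSC(C)(C)C)cc1OC
F4 | step 2 | {2-[(tert-butylsulfanyl)methyl]-4,5-dimethoxyphenyl}lithium | [Li]c1cc(OC)c(OC)cc1CSC(C)(C)C
F5 | step 2 | rac-{2-[(tert-butylsulfanyl)methyl]-4,5-dimethoxyphenyl}(3,4-dimethoxyphenyl)methanol | COc1ccc(C(O)c2cc(OC)c(OC)cc2CSC(C)(C)C)cc1OC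
F6 | step 3 | 1-(3,4-dimethoxyphenyl)-6,7-dimethoxy-1,4-dihydro-2,3-benzoxathiine 3-oxide (racemic, diastereomer mixture at sulfur) | COc1ccc(C2OS(=O)Cc3cc(OC)c(OC)cc32)cc1OC
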